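**Plan**

Labdane numbering is used: ring A is C1–C5 plus C10, ring B is C5–C10, C17 sits on C8, C11–C12 on C9, and the butenolide is C13–C16. The retrosynthesis cuts, in this order: C12–C13; C7–C8 (with C5 tied back to the C17 oxygen); C5–C6; C4–C18 and C4–C19; C9–C10.
Enabling feature: ring B, with C17 exocyclic on C8 and unsaturation at C5–C6, is the [3,3] isomer of the oxacycle C5–O–C17=C8–C9–C10 bearing a C6=C7 vinyl group on C5. A ring A-fused 2-vinyl-3,4-dihydro-2H-pyran can therefore be transposed into the decalin.
Forward order: ring A is bought as 2-methylcyclohexanone. A Michael addition joins the C9 carbon with both its arms, and C4 is hydroxymethylated twice. Vinyl addition and lactonisation close the oxacycle, ring B arises from it by Claisen rearrangement, and the bought butenolide ring is joined last at C12.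
Stereochemistry: C10 comes from (R)-1-phenylethylamine and C9 from the compact transition state of the same Michael step with an E-enoate. C8 is set by equilibration of the aldehyde to its equatorial epimer, and C5 by hydroxyl-directed hydrogenation anti to the C10 methyl.

Key step: step 9

Remark on the chemistry: the target SMILES corresponds to the ent-labdane series (5S,8S,9R,10S; C10 methyl α, H5 and H9 β, C17 β-equatorial), and C4 carries two like groups and is not stereogenic, so the quaternary carbon calls for the (R)-enantiomer of the amine.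

Step 1
Reactants: 1 2-methylcyclohexanone (racemic); 2 (R)-1-phenylethylamine
Product: 3 (R)-N-(2-methylcyclohexylidene)-1-phenylethanamine
Conditions: TsOH·H2O (cat.), PhMe, Dean–Stark, reflux
Reagents that add atoms: none
Why: Acid-catalysed ketimine condensation driven by azeotropic removal of water; the ring stereocentre stays labile through imine–enamine tautomerism, so both enantiomers of 1 can later be drawn into one product.

Step 2
Reactants: 4 3-(benzyloxy)propanal; 5 methyl 2-(triphenyl-λ5-phosphanylidene)acetate
Product: 6 methyl (E)-5-(benzyloxy)pent-2-enoate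
Conditions: CH2Cl2, 0 → 23 °C
Reagents that add atoms: none
Why: Wittig olefination with an ester-stabilised ylide, which reliably favours the E-alkene on which the relative configuration set in step 3 depends.

Step 3
Reactants: 3 (R)-N-(2-methylcyclohexylidene)-1-phenylethanamine; 6 methyl (E)-5-(benzyloxy)pent-2-enoate
Product: 8 methyl (3R)-5-(benzyloxy)-3-[(1S)-1-methyl-2-oxocyclohexyl]pentanoate, via adduct imine 7 (not isolated)
Conditions: THF (3 M), 1.2 GPa, 40 °C; then 10 % aq AcOH, THF, 23 °C
Reagents that add atoms: water, O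
Why: Deracemising Pfau–d'Angelo Michael addition, a reaction known to accept β-alkyl enoates under hyperbaric activation: the more substituted secondary enamine reacts through a compact chair-like aza-ene transition state on the face left open by the phenyl group of the (R)-auxiliary (10S), and the ester lies endo over nitrogen, so the E-alkene places C11 anti to C5 (9R).

Step 4
Reactants: 8 methyl (3R)-5-(benzyloxy)-3-[(1S)-1-methyl-2-oxocyclohexyl]pentanoate; 9 formaldehyde (37 % aq)
Product: 11 (3R)-5-(benzyloxy)-3-[(1S)-3,3-bis(hydroxymethyl)-1-methyl-2-oxocyclohexyl]pentanoic acid, via bis(hydroxymethyl) keto ester 10 (not isolated)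
Conditions: 37 % aq HCHO (8 equiv), K2CO3 (0.2 equiv), MeOH, 40 °C; then LiOH·H2O, 23 °C; 1 M HCl to pH 4, 0 °C
Reagents that add atoms: lithium hydroxide, [Li+].[OH-]
Why: Tollens-type double aldol hydroxymethylation followed by saponification: with C10 quaternary the ketone can enolise only towards C4, carbonate is too weak to deprotonate C8 next to the ester, the two new groups are alike so C4 is not stereogenic, and hydrolysis in the same flask masks C17 as a carboxylate for step 6.

Step 5
Reactants: 11 (3R)-5-(benzyloxy)-3-[(1S)-3,3-bis(hydroxymethyl)-1-methyl-2-oxocyclohexyl]pentanoic acid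
Product: 12 (3R)-5-(benzyloxy)-3-[(8S)-3,3,8-trimethyl-7-oxo-2,4-dioxaspiro[5.5]undecan-8-yl]pentanoic acid
Conditions: 2,2-dimethoxypropane, PPTS (cat.), CH2Cl2, 23 °C
Reagents that add atoms: 2,2-dimethoxypropane, COC(C)(C)OC
Why: Acid-catalysed transketalisation ties the 1,3-diol into a spiro 1,3-dioxane, which protects both hydroxyls and pulls the C4 substituents back from the C5 carbonyl.

Step 6
Reactants: 12 (3R)-5-(benzyloxy)-3-[(8S)-3,3,8-trimethyl-7-oxo-2,4-dioxaspiro[5.5]undecan-8-yl]pentanoic acid; 13 vinylmagnesium bromide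
Product: 15 (5S,9R,10S)-C5-vinyl δ-lactone, via hydroxy acid 14 (not isolated)
Conditions: CH2=CHMgBr (5 equiv), LaCl3·2LiCl (1 equiv), THF, 0 → 45 °C; aq NaH2PO4 work-up; crude 14, EDC·HCl, DMAP (cat.), CH2Cl2, 23 °C
Reagents that add atoms: none
Why: Lanthanide-assisted Grignard 1,2-addition to a ketone that cannot enolise, while the magnesium carboxylate made by the first equivalent is inert; the nucleophile enters axially on the face away from the axial C10 methyl and the axial C4–CH2O arm (5S, vinyl anti to the methyl), and carbodiimide lactonisation then closes the six-membered oxacycle with help from the flanking quaternary carbons.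

Step 7
Reactants: 15 (5S,9R,10S)-C5-vinyl δ-lactone
Product: 16 C17 lactol (both anomers)
Conditions: i-Bu2AlH (1.1 equiv), CH2Cl2, −78 °C; aq potassium sodium tartrate
Reagents that add atoms: none
Why: Partial reduction of a δ-lactone with one equivalent of i-Bu2AlH at low temperature stops at the aluminium hemiacetal, and the anomeric centre it creates is removed in the next step.

Step 8
Reactants: 16 C17 lactol
Product: 18 (5S,9R,10S)-ring A-fused 2-vinyl-3,4-dihydro-2H-pyran, via anomeric mesylate 17 (not isolated)
Conditions: MsCl, Et3N (5 equiv), CH2Cl2, −20 → 40 °C; chromatography on Et3N-deactivated silica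
Reagents that add atoms: methanesulfonyl chloride, CS(=O)(=O)Cl (its atoms are held only in intermediate 17)
Why: Lactol dehydration of the kind used for glycals: the anomeric mesylate loses methanesulfonate towards C8, the only neighbouring carbon that bears hydrogen, giving the cyclic enol ether under basic conditions that spare the tertiary allylic ether.

Step 9
Reactants: 18 (5S,9R,10S)-ring A-fused 2-vinyl-3,4-dihydro-2H-pyran
Product: 20 (8S,9R,10S)-octalin C8 carbaldehyde, via axial aldehyde 19 (not isolated)
Conditions: PhMe (0.02 M), i-Pr2NEt (0.2 equiv), BHT (cat.), sealed silylated glass tube, 195 °C; cool to 23 °C, DBU (0.3 equiv)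
Reagents that add atoms: none
Why: On heating, the allyl vinyl ether C8=C17–O–C5–C6=C7, which is held inside the bicycle, undergoes a concerted suprafacial [3,3] shift in which C7 bonds to C8, the crowded tertiary allylic C5–O bond breaks, C5=C6 forms and the oxygen leaves the ring as the C17 aldehyde. The closest known reaction type is the thermal Claisen rearrangement of 2-vinyl-3,4-dihydro-2H-pyrans to cyclohex-3-enecarbaldehydes. Ring B closes as a six-membered carbocycle by ring-to-ring transposition through a boat-shaped, bicyclo[2.2.2]octane-like transition state in which the axial vinyl group reaches across the oxacycle while ring A stays a chair. The only new stereocentre, C8, is first fixed by this geometry, since C7 arrives on the β face that carries the vinyl group and the formyl group ends α and axial (19); DBU then equilibrates it through the enolate to the equatorial 8S epimer 20, because the axial one suffers a 1,3-diaxial clash with the C10 methyl. C9 and C10 take no part and are carried over unchanged, and C5 becomes sp2, so the configuration set in step 6 has no bearing on the outcome. The step needs the sigmatropic path to outrun acid-induced ionisation of the tertiary allylic ether, which base-washed silylated glass, the amine buffer and dilution secure; periselectivity is given because the substrate holds only one allyl vinyl ether array.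

Step 10
Reactants: 20 (8S,9R,10S)-octalin C8 carbaldehyde
Product: 21 (8S,9R,10S)-octalin C17 alcohol
Conditions: NaBH4, MeOH–THF, 0 °C
Reagents that add atoms: none
Why: Borohydride reduction of the aldehyde, cold and fast enough that C8 keeps its equatorial configuration.

Step 11
Reactants: 21 (8S,9R,10S)-octalin C17 alcohol
Product: 22 (5S,8S,9R,10S)-trans-decalin C17 alcohol
Conditions: [Ir(cod)(PCy3)(py)]PF6 (10 mol %), H2 (10 bar), CH2Cl2, 23 °C
Reagents that add atoms: none
Why: Hydroxyl-directed homogeneous hydrogenation: the cationic iridium centre binds the β-oriented C17 hydroxyl and meets the trisubstituted C5=C6 alkene on the β face, which is also the face away from the axial C10 methyl, so hydrogen reaches C5 from β and the trans-decalin (5S) results.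

Step 12
Reactants: 22 (5S,8S,9R,10S)-trans-decalin C17 alcohol
Product: 23 C17 tert-butyldimethylsilyl ether
Conditions: TBSCl, imidazole, DMF, 23 °C
Reagents that add atoms: tert-butyldimethylsilyl chloride, CC(C)(C)[Si](C)(C)Cl
Why: Standard silylation of the primary C17 hydroxyl with a group that survives hydrogenolysis, iodination and organozinc chemistry and falls to acid at the end.

Step 13
Reactants: 23 C17 tert-butyldimethylsilyl ether
Product: 24 C12 alcohol
Conditions: H2 (1 atm), Pd/C (10 wt % Pd), EtOAc, 23 °C
Reagents that add atoms: none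
Why: Hydrogenolysis of the benzyl ether over palladium in a neutral aprotic solvent; no alkene is left to reduce, and the silyl ether and acetonide are inert.

Step 14
Reactants: 24 C12 alcohol
Product: 25 C12 iodide
Conditions: I2, PPh3, imidazole, CH2Cl2, 0 → 23 °C
Reagents that add atoms: iodine, II
Why: Appel-type iodination (Garegg–Samuelsson conditions) by SN2 displacement of the alkoxyphosphonium group at the unhindered primary C12, buffered by imidazole so that the acetonide and silyl ether stay on.

Step 15
Reactants: 26 furan-2(5H)-one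
Product: 28 3-bromofuran-2(5H)-one, via dibromolactone 27 (not isolated)
Conditions: Br2, CH2Cl2, 0 → 40 °C; then Et3N, 0 °C
Reagents that add atoms: bromine, BrBr
Why: Bromine addition across the butenolide alkene followed by E1cB loss of HBr, in which Et3N removes the acidic α-hydrogen and the β-bromide leaves, so bromine stays on the α-carbon.

Step 16
Reactants: 25 C12 iodide; 28 3-bromofuran-2(5H)-one
Product: 30 protected target, via alkylzinc iodide 29 (not isolated)
Conditions: Zn dust, LiCl, THF, 40 °C; then 28, PdCl2(dppf) (5 mol %), THF, 23 → 40 °C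
Reagents that add atoms: zinc, [Zn] (held only in intermediate 29)
Why: Negishi sp3–sp2 coupling: LiCl-assisted zinc insertion into the primary iodide gives an alkylzinc that tolerates lactone, acetal and silyl ether, and the bidentate dppf ligand on palladium favours reductive elimination over β-hydride elimination after oxidative addition into the electron-poor C–Br bond of 28.

Step 17
Reactants: 30 protected target
Product: 31 3-{2-[(1R,2S,4aS,8aS)-2,5,5-tris(hydroxymethyl)-8a-methyldecahydronaphthalen-1-yl]ethyl}furan-2(5H)-one
Conditions: 1 M aq HCl–THF (1:3), 23 → 40 °C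
Reagents that add atoms: none
Why: Aqueous acid hydrolyses the acetonide and the primary silyl ether in one operation, while the α-alkyl butenolide and the four stereocentres, none of them acid-labile, are untouched.

**Compound list**

1 | 2-methylcyclohexanone (racemic) | CC1CCCCC1=O | starting material
2 | (R)-1-phenylethylamine | C[C@@H](N)c1ccccc1 | starting material
3 | (R)-N-(2-methylcyclohexylidene)-1-phenylethanamine (ring carbon epimers, in equilibrium with the secondary enamines) | CC1CCCCC1=N[C@H](C)c2ccccc2 | intermediate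
4 | 3-(benzyloxy)propanal | O=CCCOCc1ccccc1 | starting material
5 | methyl 2-(triphenyl-λ5-phosphanylidene)acetate | COC(=O)C=P(c1ccccc1)(c1ccccc1)c1ccccc1 | starting material
6 | methyl (E)-5-(benzyloxy)pent-2-enoate | COC(=O)/C=C/CCOCc1ccccc1 | intermediate
7 | methyl (3R)-5-(benzyloxy)-3-[(1S)-1-methyl-2-{[(1R)-1-phenylethyl]imino}cyclohexyl]pentanoate (adduct imine) | C[C@]1(CCCCC1=N[C@H](C)c2ccccc2)[C@H](CCOCc3ccccc3)CC(=O)OC | intermediate
8 | methyl (3R)-5-(benzyloxy)-3-[(1S)-1-methyl-2-oxocyclohexyl]pentanoate | C[C@]1(CCCCC1=O)[C@H](CCOCc2ccccc2)CC(=O)OC | intermediate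
9 | formaldehyde | C=O | starting material
10 | methyl (3R)-5-(benzyloxy)-3-[(1S)-3,3-bis(hydroxymethyl)-1-methyl-2-oxocyclohexyl]pentanoate | C[C@]1(CCCC(CO)(CO)C1=O)[C@H](CCOCc2ccccc2)CC(=O)OC | intermediate
11 | (3R)-5-(benzyloxy)-3-[(1S)-3,3-bis(hydroxymethyl)-1-methyl-2-oxocyclohexyl]pentanoic acid | C[C@]1(CCCC(CO)(CO)C1=O)[C@H](CCOCc2ccccc2)CC(=O)O | intermediate
12 | (3R)-5-(benzyloxy)-3-[(8S)-3,3,8-trimethyl-7-oxo-2,4-dioxaspiro[5.5]undecan-8-yl]pentanoic acid | C[C@]1(CCCC2(COC(C)(C)OC2)C1=O)[C@H](CCOCc3ccccc3)CC(=O)O | intermediate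
13 | vinylmagnesium bromide | C=C[Mg]Br | starting material
14 | (3R)-5-(benzyloxy)-3-[(7S,8S)-7-ethenyl-7-hydroxy-3,3,8-trimethyl-2,4-dioxaspiro[5.5]undecan-8-yl]pentanoic acid | C[C@]1(CCCC2(COC(C)(C)OC2)[C@]1(O)C=C)[C@H](CCOCc3ccccc3)CC(=O)O | intermediate
15 | (5S,9R,10S)-vinyl lactone: trans ring A-fused δ-lactone C5–O–C17(=O)–C8–C9–C10, axial β-vinyl on C5, axial α-methyl on C10, equatorial CH2CH2OBn on C9, spiro acetonide at C4 | C[C@@]12CCCC3(COC(C)(C)OC3)[C@@]1(C=C)OC(=O)C[C@H]2CCOCc4ccccc4 | intermediate
16 | lactol of 15 (C17 hemiacetal, both anomers) | C[C@@]12CCCC3(COC(C)(C)OC3)[C@@]1(C=C)OC(O)C[C@H]2CCOCc4ccccc4 | intermediate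
17 | C17 methanesulfonate of lactol 16 | C[C@@]12CCCC3(COC(C)(C)OC3)[C@@]1(C=C)OC(OS(C)(=O)=O)C[C@H]2CCOCc4ccccc4 | intermediate
18 | (5S,9R,10S)-dihydropyran: ring A-fused 2-vinyl-3,4-dihydro-2H-pyran C5–O–C17=C8–C9–C10, other groups as in 15 | C[C@@]12CCCC3(COC(C)(C)OC3)[C@@]1(C=C)OC=C[C@H]2CCOCc4ccccc4 | intermediate
19 | (8R,9R,10S)-octalin carbaldehyde: C5=C6 alkene, axial α-formyl on C8 | C[C@@]12CCCC3(COC(C)(C)OC3)C1=CC[C@@H](C=O)[C@H]2CCOCc4ccccc4 | intermediate
20 | (8S,9R,10S)-octalin carbaldehyde: C5=C6 alkene, equatorial β-formyl on C8, equatorial CH2CH2OBn on C9, α-methyl on C10, spiro acetonide at C4 | C[C@@]12CCCC3(COC(C)(C)OC3)C1=CC[C@H](C=O)[C@H]2CCOCc4ccccc4 | intermediate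
21 | (8S,9R,10S)-octalin C17 alcohol | C[C@@]12CCCC3(COC(C)(C)OC3)C1=CC[C@H](CO)[C@H]2CCOCc4ccccc4 | intermediate
22 | (5S,8S,9R,10S)-trans-decalin C17 alcohol (H5 β) | C[C@@]12CCCC3(COC(C)(C)OC3)[C@H]1CC[C@H](CO)[C@H]2CCOCc4ccccc4 | intermediate
23 | C17 tert-butyldimethylsilyl ether of 22 | C[C@@]12CCCC3(COC(C)(C)OC3)[C@H]1CC[C@H](CO[Si](C)(C)C(C)(C)C)[C@H]2CCOCc4ccccc4 | intermediate
24 | C12 alcohol (C17 OTBS, C4 acetonide) | C[C@@]12CCCC3(COC(C)(C)OC3)[C@H]1CC[C@H](CO[Si](C)(C)C(C)(C)C)[C@H]2CCO | intermediate
25 | C12 iodide (C17 OTBS, C4 acetonide) | C[C@@]12CCCC3(COC(C)(C)OC3)[C@H]1CC[C@H](CO[Si](C)(C)C(C)(C)C)[C@H]2CCI | intermediate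
26 | furan-2(5H)-one | O=C1C=CCO1 | starting material
27 | 3,4-dibromodihydrofuran-2(3H)-one (racemic trans) | O=C1OCC(Br)C1Br | intermediate
28 | 3-bromofuran-2(5H)-one | O=C1OCC=C1Br | intermediate
29 | C12 alkylzinc iodide from 25 | C[C@@]12CCCC3(COC(C)(C)OC3)[C@H]1CC[C@H](CO[Si](C)(C)C(C)(C)C)[C@H]2CC[Zn]I | intermediate
30 | protected target: C12–C13 coupled butenolide, C17 OTBS, C4 acetonide | C[C@@]12CCCC3(COC(C)(C)OC3)[C@H]1CC[C@H](CO[Si](C)(C)C(C)(C)C)[C@H]2CCC4=CCOC4=O | intermediate
31 | 3-{2-[(1R,2S,4aS,8aS)-2,5,5-tris(hydroxymethyl)-8a-methyldecahydronaphthalen-1-yl]ethyl}furan-2(5H)-one (CNP0271381.1) | C[C@@]12CCCC(CO)(CO)[C@H]1CC[C@H](CO)[C@H]2CCC1=CCOC1=O | target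

Total step count: 17. Longest linear sequence: 15 steps (1, 3 to 14, 16, 17) from 2-methylcyclohexanone.

**Steps most likely to fail**

Step 3. The C9–C10 bond may form too slowly at a β-alkyl enoate even under pressure. A long reaction time could also let the addition reverse and wear down the control at C9 and C10. The fallback activates the acceptor electronically instead of by pressure. It sets out from imine 3 and aldehyde 4. Knoevenagel condensation of 4 with dimethyl malonate (TiCl4, pyridine, THF) would give dimethyl 2-[3-(benzyloxy)propylidene]propanedioate F1. Imine 3 should add to F1 at ambient pressure to give the malonate adduct imine F2. Aqueous AcOH would hydrolyse F2 to the keto malonate F3. Krapcho dealkoxycarbonylation (LiCl, wet DMSO, 150 °C) removes the extra ester and brings the material back to the route at 8.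

Step 6. The vinyl nucleophile may fail to reach a carbonyl carbon flanked by two quaternary carbons, so that the reagent is used up without addition. The fallback sets out from keto acid 12 and uses a slimmer sp-hybridised nucleophile. HC≡CMgBr with LaCl3·2LiCl in THF would give the ethynyl hydroxy acid F4, and EDC·HCl with DMAP would close it to the ethynyl lactone F5. Semi-hydrogenation (H2, Pd/CaCO3 poisoned with Pb(OAc)2, quinoline, EtOAc) turns the alkyne into the vinyl group and returns to the route at 15.

Step 9. At about 195 °C, ionisation of the tertiary allylic C5–O bond or unspecific thermal breakdown may overtake the sigmatropic shift. The fallback keeps the same C7–C8 bond formation and the same closure of ring B, but raises C17 to the acid level so that the shift runs near 110 °C. It sets out from lactone 15. LDA, then TBSCl and DMPU in THF at −78 °C, would give the silyl ketene acetal F6. In refluxing PhMe, F6 should undergo the Ireland–Claisen variant of the rearrangement to give the axial silyl ester F7. LiAlH4 reduces F7 to the axial C17 alcohol F8. Dess–Martin oxidation gives aldehyde 19, and DBU equilibrates it, which returns to the route at 20.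

**Further compounds**

F1 | step 3 | dimethyl 2-[3-(benzyloxy)propylidene]propanedioate | COC(=O)C(=CCCOCc1ccccc1)C(=O)OC
F2 | step 3 | dimethyl 2-{(1R)-3-(benzyloxy)-1-[(1S)-1-methyl-2-{[(1R)-1-phenylethyl]imino}cyclohexyl]propyl}propanedioate | C[C@]1(CCCCC1=N[C@H](C)c2ccccc2)[C@H](CCOCc3ccccc3)C(C(=O)OC)C(=O)OC
F3 | step 3 | dimethyl 2-{(1R)-3-(benzyloxy)-1-[(1S)-1-methyl-2-oxocyclohexyl]propyl}propanedioate | C[C@]1(CCCCC1=O)[C@H](CCOCc2ccccc2)C(C(=O)OC)C(=O)OC
F4 | step 6 | (3R)-5-(benzyloxy)-3-[(7S,8S)-7-ethynyl-7-hydroxy-3,3,8-trimethyl-2,4-dioxaspiro[5.5]undecan-8-yl]pentanoic acid | C[C@]1(CCCC2(COC(C)(C)OC2)[C@]1(O)C#C)[C@H](CCOCc3ccccc3)CC(=O)O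
F5 | step 6 | (5S,9R,10S)-ethynyl lactone, as 15 with ethynyl in place of vinyl on C5 | C[C@@]12CCCC3(COC(C)(C)OC3)[C@@]1(C#C)OC(=O)C[C@H]2CCOCc4ccccc4
F6 | step 9 | tert-butyldimethylsilyl ketene acetal of lactone 15 (C17 OTBS, C17=C8) | C[C@@]12CCCC3(COC(C)(C)OC3)[C@@]1(C=C)OC(O[Si](C)(C)C(C)(C)C)=C[C@H]2CCOCc4ccccc4
F7 | step 9 | (8R,9R,10S)-octalin C8 carboxylic acid tert-butyldimethylsilyl ester (axial) | C[C@@]12CCCC3(COC(C)(C)OC3)C1=CC[C@@H](C(=O)O[Si](C)(C)C(C)(C)C)[C@H]2CCOCc4ccccc4
F8 | step 9 | (8R,9R,10S)-octalin C17 alcohol (axial CH2OH) | C[C@@]12CCCC3(COC(C)(C)OC3)C1=CC[C@@H](CO)[C@H]2CCOCc4ccccc4
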